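**Plan**

- Retrosynthesis: the 5-OH is first traced back to a 5-OMe (a helper that makes ring A symmetric). Ring C is then cut at O1–C2 and at C4–C4a in one operation, giving 4-geranyl-3,5-dimethoxyphenol and (E)-3,4-dimethoxycinnamoyl chloride. The phenol is cut at the aryl–CH2 bond of the geranyl chain, back to 3,5-dimethoxyphenol and geranyl bromide.
- Enabling feature: ring A is a phloroglucinol-type ring. C4a is ortho or para to three oxygens (O1, 5-O, 7-O) and sits next to the phenolic O1, so O1 and C4a act as a 1,3-O,C-bis-nucleophile towards the acyl carbon C4 and the β-carbon C2 of the cinnamoyl unit. With 5-O and 7-O both methylated, the phenol has two identical ortho carbons, a para carbon blocked by geranyl and a single free OH.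
- Forward order: silylate 3,5-dimethoxyphenol, metalate between the two methoxy groups, allylate with geranyl bromide, desilylate. Prepare the acid chloride. Ring C then arises on the finished ring A in one telescoped operation: magnesium-templated ortho C-acylation followed by catalytic asymmetric 6-endo oxa-Michael closure. Chelation-controlled 5-O-demethylation comes last.
- Stereochemistry: C2 (S), the only stereocenter, is set in the ring closure by a cinchona-derived bifunctional thiourea. The (E)-alkene of the side chain comes unchanged from geranyl bromide.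

Key step: step 5

Remark: the quinidine-derived thiourea is assumed to favour attack on the Si face of the enone β-carbon, which gives (2S); if the sense is the opposite, its quinine-derived pseudoenantiomer takes its place with nothing else changed.

**Route**

Step 1
Reactants: 1 3,5-dimethoxyphenol
Product: 2 (3,5-dimethoxyphenoxy)tri(propan-2-yl)silane
Conditions: i-Pr3SiCl, imidazole, DMF, rt
Reagents that add atoms: chlorotri(propan-2-yl)silane, CC(C)[Si](Cl)(C(C)C)C(C)C
Why: Silylation of a phenol with a silyl chloride and imidazole should give a bulky aryl silyl ether that is stable to alkyllithiums, directs metalation poorly and shields both of its ortho positions, which prepares the regiochemistry of step 2.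

Step 2
Reactants: 2 (3,5-dimethoxyphenoxy)tri(propan-2-yl)silane; 3 geranyl bromide, (2E)-1-bromo-3,7-dimethylocta-2,6-diene
Product: 6 {4-[(2E)-3,7-dimethylocta-2,6-dien-1-yl]-3,5-dimethoxyphenoxy}tri(propan-2-yl)silane, via aryllithium 4 (not isolated), via arylcopper 5 (not isolated)
Conditions: n-BuLi, THF, 0 °C to rt; CuBr·SMe2, −78 to −40 °C; geranyl bromide, −40 to 0 °C
Reagents that add atoms: none
Why: Directed ortho-metalation should take place at the ring carbon flanked by the two methoxy groups (doubly activated, while the carbons next to the silyl ether are shielded), and the arylcopper formed by transmetalation should be allylated by SN2 attack at the CH2 end of the primary allylic bromide, which keeps the (E)-alkene.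

Step 3
Reactants: 6 {4-[(2E)-3,7-dimethylocta-2,6-dien-1-yl]-3,5-dimethoxyphenoxy}tri(propan-2-yl)silane
Product: 7 4-[(2E)-3,7-dimethylocta-2,6-dien-1-yl]-3,5-dimethoxyphenol
Conditions: Bu4NF, AcOH, THF, 0 °C
Reagents that add atoms: none
Why: Fluoride-induced cleavage of the aryl silyl ether, buffered with acetic acid so that the electron-rich phenol is released in its neutral form, should leave the ethers and the diene untouched.

Step 4
Reactants: 8 (2E)-3-(3,4-dimethoxyphenyl)prop-2-enoic acid
Product: 9 (2E)-3-(3,4-dimethoxyphenyl)prop-2-enoyl chloride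
Conditions: (COCl)2, cat. DMF, CH2Cl2, 0 °C to rt, volatiles removed
Reagents that add atoms: oxalyl chloride, ClC(=O)C(=O)Cl
Why: Acid chloride formation through the chloroiminium species from DMF and oxalyl chloride should proceed without change to the (E)-alkene or the aryl ethers.

Step 5
Reactants: 7 4-[(2E)-3,7-dimethylocta-2,6-dien-1-yl]-3,5-dimethoxyphenol; 9 (2E)-3-(3,4-dimethoxyphenyl)prop-2-enoyl chloride
Product: 13 (2S)-2-(3,4-dimethoxyphenyl)-6-[(2E)-3,7-dimethylocta-2,6-dien-1-yl]-5,7-dimethoxy-2,3-dihydro-4H-chromen-4-one, via magnesium phenolate 10 (not isolated), via magnesium chelate 11 (not isolated), via chalcone 12 (not isolated)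
Conditions: EtMgBr, Et2O, 0 °C, then solvent change to toluene; 9, 2,6-di-tert-butyl-4-methylpyridine, 0 °C to rt; pH 7 phosphate buffer, toluene layer dried over Na2SO4 and used as it is; thiourea from 9-amino-9-deoxy-epi-quinidine and 3,5-bis(trifluoromethyl)phenyl isothiocyanate (10 mol %), toluene, 0 °C
Reagents that add atoms: none
Why: Phenolate 10 binds acid chloride 9 at magnesium and passes the acyl carbon to the neighbouring ring carbon through a six-membered chelated transition state (templated ortho Friedel–Crafts acylation; closest known type: coordinated ortho-acylation of bromomagnesium phenolates by acid chlorides, α,β-unsaturated ones included), the hindered pyridine taking up HCl so that chelate 11 and, after the buffer, the free 2'-hydroxychalcone 12 result. The thiourea then closes ring C by 6-endo-trig oxa-Michael addition of the phenol oxygen to the enone β-carbon (closest known type: organocatalytic enantioselective cyclization of 2'-hydroxychalcones to flavanones). C2, the only new stereocenter, is under catalyst control: the thiourea hydrogen-bonds the C4 carbonyl, the quinuclidine deprotonates the phenol, and the resulting ion pair delivers oxygen to the Si face of the β-carbon, which gives (S). The step needs C- over O-acylation and attack at the acyl carbon instead of the β-carbon, which the magnesium template in non-coordinating toluene secures; it needs no site control, because in 7 the two methoxy groups make both ortho carbons identical, the geranyl chain blocks the para carbon and the single OH leaves only one oxygen that can close the ring. Kinetic control over the reversible closure is favoured by the neutral medium and the low temperature, and the 6'-methoxy group, which twists the enone out of the aryl plane, should make the closure fast under these mild conditions.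

Step 6
Reactants: 13 (2S)-2-(3,4-dimethoxyphenyl)-6-[(2E)-3,7-dimethylocta-2,6-dien-1-yl]-5,7-dimethoxy-2,3-dihydro-4H-chromen-4-one
Product: 14 (2S)-2-(3,4-dimethoxyphenyl)-6-[(2E)-3,7-dimethylocta-2,6-dien-1-yl]-5-hydroxy-7-methoxy-2,3-dihydro-4H-chromen-4-one
Conditions: MgI2·OEt2, THF, 50 °C; aq. Na2S2O3/NH4Cl
Reagents that add atoms: none
Why: In this chelation-controlled ether cleavage magnesium bridges the C4 carbonyl and the peri 5-methoxy oxygen and iodide removes that methyl group by SN2, so the 7-, 3'- and 4'-methoxy groups, which cannot chelate, should stay, while the weak Lewis acid should spare the geranyl chain and leave C2 untouched.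

**Compound list**

1 | 3,5-dimethoxyphenol | COc1cc(O)cc(OC)c1 | starting material
2 | (3,5-dimethoxyphenoxy)tri(propan-2-yl)silane | COc1cc(O[Si](C(C)C)(C(C)C)C(C)C)cc(OC)c1 | intermediate
3 | geranyl bromide, (2E)-1-bromo-3,7-dimethylocta-2,6-diene | BrC/C=C(\C)CCC=C(C)C | starting material
4 | {2,6-dimethoxy-4-[tri(propan-2-yl)silyloxy]phenyl}lithium | COc1cc(O[Si](C(C)C)(C(C)C)C(C)C)cc(OC)c1[Li] | intermediate
5 | {2,6-dimethoxy-4-[tri(propan-2-yl)silyloxy]phenyl}copper | COc1cc(O[Si](C(C)C)(C(C)C)C(C)C)cc(OC)c1[Cu] | intermediate
6 | {4-[(2E)-3,7-dimethylocta-2,6-dien-1-yl]-3,5-dimethoxyphenoxy}tri(propan-2-yl)silane | COc1cc(O[Si](C(C)C)(C(C)C)C(C)C)cc(OC)c1C/C=C(\C)CCC=C(C)C | intermediate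
7 | 4-[(2E)-3,7-dimethylocta-2,6-dien-1-yl]-3,5-dimethoxyphenol | COc1cc(O)cc(OC)c1C/C=C(\C)CCC=C(C)C | intermediate
8 | (2E)-3-(3,4-dimethoxyphenyl)prop-2-enoic acid | COc1ccc(/C=C/C(=O)O)cc1OC | starting material
9 | (2E)-3-(3,4-dimethoxyphenyl)prop-2-enoyl chloride | COc1ccc(/C=C/C(=O)Cl)cc1OC | intermediate
10 | bromomagnesium 4-[(2E)-3,7-dimethylocta-2,6-dien-1-yl]-3,5-dimethoxyphenolate | COc1cc(O[Mg]Br)cc(OC)c1C/C=C(\C)CCC=C(C)C | intermediate
11 | bromomagnesium phenolate (carbonyl chelate) of chalcone 12 | COc1ccc(/C=C/C(=O)c2c(O[Mg]Br)cc(OC)c(C/C=C(\C)CCC=C(C)C)c2OC)cc1OC | intermediate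
12 | (2E)-1-{3-[(2E)-3,7-dimethylocta-2,6-dien-1-yl]-6-hydroxy-2,4-dimethoxyphenyl}-3-(3,4-dimethoxyphenyl)prop-2-en-1-one | COc1ccc(/C=C/C(=O)c2c(O)cc(OC)c(C/C=C(\C)CCC=C(C)C)c2OC)cc1OC | intermediate
13 | (2S)-2-(3,4-dimethoxyphenyl)-6-[(2E)-3,7-dimethylocta-2,6-dien-1-yl]-5,7-dimethoxy-2,3-dihydro-4H-chromen-4-one | COc1ccc([C@@H]2CC(=O)c3c(cc(OC)c(C/C=C(\C)CCC=C(C)C)c3OC)O2)cc1OC | intermediate
14 | (2S)-2-(3,4-dimethoxyphenyl)-6-[(2E)-3,7-dimethylocta-2,6-dien-1-yl]-5-hydroxy-7-methoxy-2,3-dihydro-4H-chromen-4-one | COc1ccc([C@@H]2CC(=O)c3c(cc(OC)c(C/C=C(\C)CCC=C(C)C)c3O)O2)cc1OC | target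

**Step count**

Total steps: 6. Longest linear sequence: 5 steps (1, 2, 3, 5, 6); step 4 is a one-step branch.

**Steps most likely to fail**

Step 5. The enantiofacial discrimination in the oxa-Michael closure of a chalcone without an extra activating group may be insufficient. Uncatalysed background closure and reversible ring opening may further erode the enantiomeric purity. The fallback sets the stereocenter by an asymmetric 1,4-arylation of a chromone and forms the C2–aryl bond last. It sets out from 7 and comes back to the route at 13. Phenol 7 is converted into its bromomagnesium phenolate and C-acetylated with acetyl chloride in toluene to give 1-{3-[(2E)-3,7-dimethylocta-2,6-dien-1-yl]-6-hydroxy-2,4-dimethoxyphenyl}ethan-1-one F1. Heating with N,N-dimethylformamide dimethyl acetal should give the enaminone (2E)-3-(dimethylamino)-1-{3-[(2E)-3,7-dimethylocta-2,6-dien-1-yl]-6-hydroxy-2,4-dimethoxyphenyl}prop-2-en-1-one F2. On treatment with acetic acid or silica gel this should close with loss of dimethylamine to 6-[(2E)-3,7-dimethylocta-2,6-dien-1-yl]-5,7-dimethoxy-4H-chromen-4-one F3. Rhodium-catalysed asymmetric 1,4-addition of 3,4-dimethoxyphenylboronic acid (Hayashi–Miyaura reaction; [Rh(OH)(cod)]2 with an atropisomeric bisphosphine carrying electron-poor aryl groups, the enantiomer chosen for the (S) product, toluene/H2O) should then give 13. The isolated trisubstituted alkenes of the geranyl chain are not expected to react.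

Step 6. The Lewis acid may promote opening and reclosure of ring C at the p-alkoxybenzylic C2–O1 bond, with loss of configuration at C2. The fallback moves the demethylation to a stage where no stereocenter exists yet. It sets out from 7 and comes back to the route at 14. Phenol 7 is taken as above to 6-[(2E)-3,7-dimethylocta-2,6-dien-1-yl]-5,7-dimethoxy-4H-chromen-4-one F3. Its 5-methoxy group is cleaved with MgI2·OEt2 in THF under the same chelation control to give 6-[(2E)-3,7-dimethylocta-2,6-dien-1-yl]-5-hydroxy-7-methoxy-4H-chromen-4-one F4. The rhodium-catalysed asymmetric 1,4-addition of 3,4-dimethoxyphenylboronic acid to F4 should then give 14 directly.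

Step 2. Deprotonation may go in part to a ring carbon next to the silyl ether, followed by migration of silicon from oxygen to carbon, so that the allyl chain would enter at the wrong position. The fallback replaces the deprotonation by electrophilic bromination and bromine–lithium exchange. It sets out from 2 and comes back to the route at 4. N-Bromosuccinimide in MeCN at 0 °C should brominate 2 at the carbon para to the shielding silyloxy group to give (4-bromo-3,5-dimethoxyphenoxy)tri(propan-2-yl)silane F5. Treatment with t-BuLi (2 equiv, THF, −78 °C) should give aryllithium 4 at a defined position, which is carried on as in step 2.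

**Further compounds**

F1 | step 5 | 1-{3-[(2E)-3,7-dimethylocta-2,6-dien-1-yl]-6-hydroxy-2,4-dimethoxyphenyl}ethan-1-one | CC(=O)c1c(O)cc(OC)c(C/C=C(\C)CCC=C(C)C)c1OC
F2 | step 5 | (2E)-3-(dimethylamino)-1-{3-[(2E)-3,7-dimethylocta-2,6-dien-1-yl]-6-hydroxy-2,4-dimethoxyphenyl}prop-2-en-1-one | CN(C)/C=C/C(=O)c1c(O)cc(OC)c(C/C=C(\C)CCC=C(C)C)c1OC
F3 | step 5 | 6-[(2E)-3,7-dimethylocta-2,6-dien-1-yl]-5,7-dimethoxy-4H-chromen-4-one | COc1cc2occc(=O)c2c(OC)c1C/C=C(\C)CCC=C(C)C
F4 | step 6 | 6-[(2E)-3,7-dimethylocta-2,6-dien-1-yl]-5-hydroxy-7-methoxy-4H-chromen-4-one | COc1cc2occc(=O)c2c(O)c1C/C=C(\C)CCC=C(C)C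
F5 | step 2 | (4-bromo-3,5-dimethoxyphenoxy)tri(propan-2-yl)silane | COc1cc(O[Si](C(C)C)(C(C)C)C(C)C)cc(OC)c1Br
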